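## Structural features

The target is a verticillane-type bicyclo[9.3.1]pentadecane. Ring A is a cyclohexanone made of C1, C14, C13 (C=O), C12 (=C18H2), C11 and C15 (CMe2). It shares the unit C1–C15–C11 with a twelve-membered carbocycle C1–C2–C3–C4(Me)–C5–C6–C7–C8(Me)–C9–C10(OAc)–C11–C15. The bonds C1–C2 and C11–C10 leave ring A on opposite faces (1R,11S), so the nine-carbon bridge spans the gem-dimethyl carbon in a trans sense. There are seven stereocentres: C1 and C11 flank the quaternary C15, C10 (R, acetoxy) is bonded directly to C11, and the two trisubstituted epoxides are (3R,4R), from an E alkene, and (7R,8S), from a Z alkene. The fragile groups are the α-methylene ketone (a Michael acceptor that is lost to base or nucleophiles), the two acid-labile trisubstituted epoxides, and the C10 acetate next to the C7–C8 epoxide. The real difficulty is threefold: placing C1 and C11 trans across a quaternary carbon, closing a trans-bridged twelve-membered ring that holds one E and one Z trisubstituted alkene, and setting four epoxide stereocentres that have no neighbouring handle. The key step exploits the twofold axis through C13 and C15 that ring A has once C18 is removed: C1–C2 and C11–C10 become homotopic bonds to two vinyl groups on the β-carbons of a flat, achiral cyclohexadienone.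

## Logic of the disconnections

29 ⇒ 27 (through 28). The acetyl group is removed and the C10 oxygen is joined to C18, so the enone C12=C18 and the C10 oxygen are stored together as a five-membered cyclic β-alkoxy ketone. This removes both sensitive functions of ring A at once. The forward step must open that ether by E1cB against a ring–chain equilibrium, so the C10 alkoxide has to be acylated as it is released.

27 ⇒ 26 ⇒ 25. The C13 ketone is taken back to the alcohol and its silyl ether. The β-alkoxy ketone is then absent while bases, hydrides and oxidants are used. The forward deprotection and oxidation must be neutral enough for two trisubstituted epoxides.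

25 ⇒ 24. The four C–O bonds C3–O, C4–O, C7–O and C8–O are cut. Both epoxides have an R-configured CH carbon, so a single chiral dioxirane can make both, and the E and Z geometries translate into the trans and cis epoxides. Four stereocentres are reduced to two alkene geometries. The forward step requires that catalyst control prevail over the facial bias of the macrocycle at both alkenes.

24 ⇒ 23 ⇒ 22. The C5–C6 bond is cut, the only sp3–sp3 bond of the large ring that is allylic on both sides and remote from every stereocentre. A sulfone on C6 supplies the nucleophile and is then removed. The bicycle becomes ring A with two open arms. The forward step needs high-dilution closure of a strained twelve-membered ring and retention of both alkene geometries in alkylation and desulfonylation.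

22 ⇒ 21 ⇒ 20 ⇒ 18 + 19, and 18 ⇒ 17 ⇒ 16. The C3=C4 double bond is cut. An E-trisubstituted alkene bearing methyl is the reliable outcome of a stabilised α-methyl ylide, and 19 brings C4, its methyl and C5 in one reagent. The C3 aldehyde comes from the C1 vinyl group by anti-Markovnikov hydration and oxidation. The forward steps need hydroboration of the monosubstituted alkene beside the trisubstituted one, and E selectivity.

16 ⇒ 13 ⇒ 10 + 12, and 12 ⇒ 11. The C8–C9 bond is cut, which places the whole Z-trisubstituted alkene (C6, C7, C8 and its methyl) in a four-carbon reagent whose geometry is fixed by trans-hydroalumination of an alkynol. The forward step must join an sp2 carbon to a β-alkoxy primary iodide without β-elimination and without loss of the Z geometry.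

10 ⇒ 9 ⇒ 8 ⇒ 7. The C10–O bond and the C9–I bond are cut. The hydroxymethyl group on C12 reaches only the vinyl group on C11, so this one step tells the two vinyl groups apart, installs the C10 oxygen with its configuration and leaves C9 as a handle. The forward step needs 5-exo regiochemistry and face selection by allylic 1,3-strain. The ketone is reduced and protected directly afterwards.

7 ⇒ 5 (through 6). The C12–C18 bond is cut. At this point the two α-carbons are homotopic, so no regiocontrol is needed; later C12 and C14 could not be told apart. The forward step must stop at mono-hydroxymethylation without dehydration.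

5 ⇒ 2 + 3 (through 4). The bonds C1–C2 and C11–C10 are cut together. Two C–C bonds and two stereocentres fall back to an achiral dienone and a two-carbon nucleophile. The forward step needs enantiofacial control in the first addition, trans selectivity in the second, and reactivity at β-carbons next to a quaternary centre.

2 ⇒ 1. The C5–C6 double bond is removed; 1 is commercial.

## Other disconnections considered

Alternative 1: The cut is C2–C3, an sp3–sp2 bond of the macrocycle. In the forward direction an open-chain compound A2 carries a pinacol boronate on C2 (placed by one-carbon boron homologation of a C1 boronate) and an E alkenyl iodide at C3. An intramolecular B-alkyl Suzuki–Miyaura coupling (Pd(dppf)Cl2, Cs2CO3) would close it to the bicyclic 3E,7Z-diene A1, which has the C13 and C10 oxygens silylated and the C12 methylene already in place.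
- In favour: ring closure and E geometry come in one stereoretentive step with nothing to remove afterwards. This is better than the two-step sulfone closure chosen here. The 1,2-boronate shift is stereospecific, and the two silyl ethers are orthogonal.
- Against: C1 and C11 have to be set by separate operations, because the twofold axis of ring A is not used. A primary alkyl pinacol boronate transmetalates slowly and needs strongly basic conditions at high dilution. The exocyclic methylene is carried through the epoxidation as a third alkene, and C13 must still be deprotected and oxidised.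
- Comparison: on structure, both plans end at a 3E,7Z-diene and face the same facial question in the double epoxidation (equal). On mechanism, the Suzuki closure is cleaner at the ring-forming bond (better), while the chosen plan is cleaner in how C1, C10 and C11 arise. On step economy, the closure itself is shorter for A1, but making A2 with three independent stereocentres and both geometries is expected to cost more than the symmetric entry.

Alternative 2: The cut is C9–C10, with a temporary O–C6 bond. In the forward direction aldehyde A4 (C10 as a formyl group on C11, protected hydroxymethyl on C12, silyloxymethyl on C1) and silyl dienolate A5 would combine in a vinylogous Mukaiyama aldol reaction under Ti(OiPr)4 and a chiral binaphthol. The δ-hydroxy enoate lactonises to dihydropyranone A3.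
- In favour: C10 is set by an external catalyst whose sense can be chosen, which is more adjustable than the substrate control at C10 in the chosen plan. The lactone ring forces C6 and C9 cis, so the 7Z geometry is fixed by constitution. C6 arrives as a carbonyl ready for extension.
- Against: A4 is an α-branched aldehyde beside a quaternary carbon and a β-alkoxy ketone. Substrate bias may oppose the catalyst, and the Lewis acid may cause β-elimination at C18 or epimerisation at C12. C2 and C3 have to be rebuilt from a one-carbon stub. The lactone must be reduced and C6 refunctionalised.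
- Comparison: on the Z alkene the plans are equal (ring constraint there, stereospecific trans-hydroalumination here). On C10 the alternative has the more tunable control. On step economy it is longer: after A3, lactone opening, differentiation of two hydroxyls and the whole C1 arm remain, whereas the chosen plan has both arms in place from the key step.

Alternative 3: The cut is C11–C15, the ring A bond next to the quaternary carbon. In the forward direction the fourteen-membered cembranoid A7 (isopropenyl on C1, Z enone C11=C12–C13=O) is treated with Fe(acac)3 and PhSiH3. Hydrogen-atom transfer gives the tertiary C15 radical, which adds 6-endo to C11 and would give A6 after reduction of the α-keto radical.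
- In favour: the hardest bond and ring A are made last, on a monocycle that is easier to close than the trans-bridged bicycle. C1 can come from the chiral pool. The neutral radical conditions allow epoxides and acetate to be present already. A6 is two operations from the target, comparable to the chosen endgame.
- Against: C11 (and the temporary C12) are set only by the conformation of a flexible macrocycle at the moment of attack, and the epoxides must have been installed stereoselectively on that same flexible ring. Simple reduction of the isopropenyl group and addition at C12 compete.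
- Comparison: in bonds formed per step and in convergence the alternative is the better plan. In predictability of the C1/C11 relationship the chosen plan is better, because both centres come from one catalyst-controlled event. Step economy is probably comparable and depends on access to A7.

Key step: step 2

Remark on the structures: the C2-symmetric ketone 5 as drawn is the trans (3S,5S) isomer and maps onto C1 (R) and C11 (S) of the target. The epoxides correspond to a 3E,7Z-diene. No structure needed correction.

Assumption on the ligand: the (S,S) diene ligand is taken to give (3S,5S)-5 by analogy with the usual facial model of this catalyst family. If the sense is the reverse, the (R,R) ligand is used and nothing else changes.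

Remark on temporary centres: C12 (in 7–10, 13–18, 20–27), C13 (in 9, 10, 13–18, 20–26) and C6 (in 23) are drawn as the expected major isomers. Each is erased later, so its configuration does not affect the outcome. Target numbering (C1–C18) is used for all intermediates.

## Route

Step 1
Reactants: 1 4,4-dimethylcyclohex-2-en-1-one
Product: 2 4,4-dimethylcyclohexa-2,5-dien-1-one
Conditions: DDQ, 1,4-dioxane, reflux (no acid)
Reagents that add atoms: none
Why: Quinone dehydrogenation: hydride is abstracted from C6 of the cross-conjugated dienol, the only dienol available because C4 is quaternary; acid is left out so that the dienone–phenol rearrangement cannot start.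

Step 2
Reactants: 2 4,4-dimethylcyclohexa-2,5-dien-1-one; 3 potassium vinyltrifluoroborate
Product: 5 (3S,5S)-4,4-dimethyl-3,5-divinylcyclohexan-1-one, via monovinyl enone 4 (not isolated)
Conditions: [RhCl(C2H4)2]2 (2.5 mol %), (S,S)-2,5-diphenylbicyclo[2.2.2]octa-2,5-diene (5.5 mol %), aq. KOH (20 mol %), 3 (3 equiv), 1,4-dioxane–H2O, 40 °C
Reagents that add atoms: potassium vinyltrifluoroborate (3), C=C[B-](F)(F)F.[K+]
Why: This is a Hayashi–Miyaura asymmetric conjugate addition run twice in one flask: hydroxide converts the chloride dimer into the diene-ligated rhodium hydroxide, vinyl passes from boron to monovalent rhodium, the alkenylrhodium inserts one enone unit of 2, and water protonates the rhodium enolate to give 4, which re-enters the same cycle. The closest known reaction type is the rhodium/chiral diene addition of alkenylboron reagents to cyclohexenones and 4,4-disubstituted cyclohexadienones. No ring is closed; the bonds C1–C2 and C11–C10 and two stereocentres are formed. The first centre is set by the ligand, which selects one face at a β-carbon; the two β-carbons of 2 are related by the twofold axis, so either gives the same 4. At the second β-carbon the same ligand preference means the opposite ring face, which is also the face anti to the first vinyl group, so catalyst and substrate are matched and the trans ketone 5 should form in preference to the meso cis isomer. The minor enantiomer of 4 is mismatched in the second addition and should go mainly to the meso ketone, so the enantiomeric purity of 5 is expected to exceed that of 4. The step needs 1,4- over 1,2-addition and complete double addition next to a quaternary carbon; the soft alkenylrhodium nucleophile secures the first, and the small vinyl group with excess borate the second. Over-addition is impossible once both enones are consumed.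

Step 3
Reactants: 5 (3S,5S)-4,4-dimethyl-3,5-divinylcyclohexan-1-one
Product: 7 C12-hydroxymethyl ketone (CH2OH trans to the adjacent C11 vinyl), via trimethylsilyl enol ether 6 (not isolated)
Conditions: LiN(i-Pr)2, Me3SiCl, THF, −78 °C; then aq. HCHO, Yb(OTf)3 (10 mol %), THF–H2O, rt
Reagents that add atoms: formaldehyde, C=O
Why: Enolisation and silylation need no regiocontrol because the two α-carbons of 5 are homotopic; the aqueous lanthanide-triflate Mukaiyama aldol with formaldehyde then stops at mono-hydroxymethylation without dehydration. C18 should enter anti to the C11 vinyl group (also the diequatorial isomer); C12 is a temporary centre that becomes sp2 in step 20.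

Step 4
Reactants: 7 C12-hydroxymethyl ketone
Product: 8 iodo ether ketone (trans-fused tetrahydrofuran C12–C18–O–C10–C11, CH2I on C10 trans to C15 across the new ring)
Conditions: I2, NaHCO3, MeCN, 0 °C
Reagents that add atoms: iodine, II
Why: Iodoetherification, 5-exo-trig: only the vinyl group on C11 is within reach of the C18 hydroxyl, so the two vinyl groups are told apart and oxygen adds to the internal carbon C10. C10 is set by allylic 1,3-strain: in the cyclisation transition state H11, not the quaternary C15, eclipses C10=C9, so C9 ends cis to H11 on the new ring, which is the 10R configuration of the target.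

Step 5
Reactants: 8 iodo ether ketone
Product: 9 C13 alcohol (OH axial, on the ring A face of C2 and C18)
Conditions: LiBH(s-Bu)3, THF, −78 °C
Reagents that add atoms: none
Why: Ketone reduction by a bulky trialkylborohydride, with equatorial hydride delivery; it removes the base-sensitive β-alkoxy ketone before any basic step, and the primary iodide is inert at this temperature. C13 is a temporary centre, reoxidised in step 19.

Step 6
Reactants: 9 C13 alcohol
Product: 10 C13 tert-butyldimethylsilyl ether
Conditions: t-BuMe2SiOTf, 2,6-lutidine, CH2Cl2, −78 → 0 °C
Reagents that add atoms: tert-butyldimethylsilyl trifluoromethanesulfonate, CC(C)(C)[Si](C)(C)OS(=O)(=O)C(F)(F)F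
Why: Silyl ether formation with a silyl triflate and a hindered base, chosen because the axial alcohol is hindered; the ether must last through steps 8–17.

Step 7
Reactants: 11 but-2-yn-1-ol
Product: 12 (Z)-3-iodobut-2-en-1-ol
Conditions: NaAlH2(OCH2CH2OMe)2, THF, 0 °C → rt; then I2, THF, −78 → 0 °C
Reagents that add atoms: iodine, II
Why: Alkoxide-directed trans-hydroalumination of a propargylic alcohol (hydride to C2, aluminium to C3 in a five-membered alanate), then iodinolysis with retention; iodine and CH2OH end cis, the geometry that becomes the 7Z alkene.

Step 8
Reactants: 10 C13 silyl ether iodide; 12 (Z)-3-iodobut-2-en-1-ol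
Product: 13 Z allylic alcohol (C9–C8(Me)=C7H–C6H2OH on C10, C9 and C6 cis)
Conditions: NiBr2(MeOCH2CH2OMe) (10 mol %), 4,4′-di-tert-butyl-2,2′-bipyridine (10 mol %), Mn powder, NaI (cat.), DMA, 25 °C
Reagents that add atoms: (Z)-3-iodobut-2-en-1-ol (12), C/C(I)=C/CO
Why: Nickel-catalysed reductive cross-electrophile coupling of an alkyl iodide with an alkenyl iodide: the alkenyl iodide adds to zerovalent nickel with retention, the alkyl iodide enters as the C9 radical, and reductive elimination forms C8–C9. A β-alkoxy radical does not fragment, manganese does not insert into the C–I bond (so no metal-induced β-elimination), and the trans arrangement of C10 and C2 on ring A rules out radical cyclisation onto the vinyl group.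

Step 9
Reactants: 13 Z allylic alcohol
Product: 16 Z allylic phenyl sulfone (PhSO2 on C6), via allylic mesylate 14 (not isolated), via allylic bromide 15 (not isolated)
Conditions: MsCl, Et3N, THF, −40 °C; LiBr, 0 °C; then PhSO2Na, DMF, rt
Reagents that add atoms: sodium benzenesulfinate, [Na+].[O-]S(=O)c1ccccc1
Why: Two successive SN2 displacements at the primary allylic carbon (bromide, then S-alkylation of the sulfinate) leave the Z alkene untouched; the sulfone later makes C6 the nucleophile.

Step 10
Reactants: 16 Z allylic phenyl sulfone
Product: 17 primary alcohol at C3 (C1–CH2CH2OH)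
Conditions: 9-BBN, THF, 0 °C → rt; then aq. NaOH, H2O2, 0 °C
Reagents that add atoms: hydrogen peroxide, OO
Why: Hydroboration–oxidation: 9-BBN takes the monosubstituted C2=C3 alkene far faster than the trisubstituted C7=C8 and places boron on the terminal carbon C3.

Step 11
Reactants: 17 primary alcohol
Product: 18 C3 aldehyde
Conditions: Dess–Martin periodinane, NaHCO3, CH2Cl2, 0 °C → rt
Reagents that add atoms: none
Why: Dess–Martin oxidation under buffered conditions; sulfone and silyl ether are inert and there is no stereocentre α to the aldehyde.

Step 12
Reactants: 18 C3 aldehyde; 19 ethyl 2-(triphenylphosphoranylidene)propanoate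
Product: 20 ethyl (E)-enoate (C3H=C4(Me)–C5O2Et, C2 trans to C5)
Conditions: toluene, 80 °C
Reagents that add atoms: ethyl 2-(triphenylphosphoranylidene)propanoate (19), CCOC(=O)C(C)=P(c1ccccc1)(c1ccccc1)c1ccccc1
Why: Wittig olefination with a stabilised α-methyl ylide gives the E-trisubstituted enoate and brings in C4, its methyl and C5; the ylide is too weakly basic to deprotonate the sulfone.

Step 13
Reactants: 20 ethyl (E)-enoate
Product: 21 (E)-allylic alcohol at C5
Conditions: i-Bu2AlH, CH2Cl2, −78 °C
Reagents that add atoms: none
Why: 1,2-Reduction of the enoate by a dialkylaluminium hydride at low temperature; sulfone, silyl ether and alkenes are untouched.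

Step 14
Reactants: 21 (E)-allylic alcohol
Product: 22 (E)-allylic bromide at C5
Conditions: CBr4, PPh3, CH2Cl2, −20 → 0 °C
Reagents that add atoms: carbon tetrabromide, BrC(Br)(Br)Br
Why: Appel bromination under neutral conditions, SN2 at the primary allylic carbon; the bromide is used at once.

Step 15
Reactants: 22 (E)-allylic bromide
Product: 23 macrocyclic sulfone (twelve-membered ring closed at C5–C6, PhSO2 on C6, both C6 epimers)
Conditions: KN(SiMe3)2, THF, −20 °C, slow addition of 22 (final 0.002 M)
Reagents that add atoms: none
Why: Intramolecular alkylation of the α-sulfonyl allylic carbanion by the allylic bromide (SN2, twelve-membered ring, high dilution); the carbanion reacts at its α-carbon C6 and both alkene geometries are kept at low temperature. C6 is a temporary centre.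

Step 16
Reactants: 23 macrocyclic sulfone
Product: 24 macrocyclic 3E,7Z-diene (tetrahydrofuran and C13 silyl ether intact)
Conditions: PdCl2[Ph2P(CH2)3PPh2] (10 mol %), LiBHEt3, THF, 0 °C
Reagents that add atoms: none
Why: Palladium-catalysed reductive desulfonylation: the allylic sulfone ionises to a π-allylpalladium and hydride attacks the less substituted terminus C6, so C7=C8 stays in place; fast hydride capture at 0 °C is relied on to keep the Z geometry.

Step 17
Reactants: 24 macrocyclic 3E,7Z-diene
Product: 25 bis-epoxide (3R,4R and 7R,8S) with C13 silyl ether
Conditions: D-fructose-derived Shi ketone (0.6 equiv), KHSO5 (as 2KHSO5·KHSO4·K2SO4), K2CO3, Bu4NHSO4, MeCN–CH2(OMe)2–aq. Na2B4O7 buffer, 0 °C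
Reagents that add atoms: potassium peroxymonosulfate, [K+].[O-]S(=O)(=O)OO
Why: Shi epoxidation: the chiral dioxirane transfers oxygen through a spiro transition state to the face that makes the CH carbon of a trisubstituted alkene R; this gives (3R,4R) from the E alkene and (7R,8S) from the Z alkene, so one catalyst enantiomer serves both. The substrate carries only ether and silyl ether groups, so the basic medium is harmless.

Step 18
Reactants: 25 bis-epoxide silyl ether
Product: 26 bis-epoxy C13 alcohol
Conditions: Bu4NF, THF, 0 → 40 °C
Reagents that add atoms: none
Why: Fluoride desilylation, which is neutral towards the trisubstituted epoxides and the cyclic ether.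

Step 19
Reactants: 26 bis-epoxy alcohol
Product: 27 bis-epoxy keto ether
Conditions: Dess–Martin periodinane, NaHCO3, CH2Cl2, 0 °C
Reagents that add atoms: none
Why: Dess–Martin oxidation buffered with hydrogen carbonate restores the C13 ketone without exposing the epoxides to acid.

Step 20
Reactants: 27 bis-epoxy keto ether
Product: 29 target (CNP0339728.4), via hydroxy enone 28 (not isolated)
Conditions: DBU, Ac2O, DMAP (cat.), CH2Cl2, 0 °C → rt
Reagents that add atoms: acetic anhydride, CC(=O)OC(C)=O
Why: E1cB (retro-oxa-Michael) opening: DBU forms the C12 enolate reversibly, which expels the C10 alkoxide and unveils C12=C18; because re-closure by 5-endo oxa-Michael addition makes this an equilibrium, acetic anhydride and DMAP are present to acylate 28 as it forms, which makes the opening irreversible and installs the acetate. The C10–O bond is never broken, so C10 keeps its configuration.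

## Compound list

1 | 4,4-dimethylcyclohex-2-en-1-one | CC1(C)CCC(=O)C=C1 | starting material
2 | 4,4-dimethylcyclohexa-2,5-dien-1-one | O=C1C=CC(C)(C)C=C1 | intermediate
3 | potassium vinyltrifluoroborate | C=C[B-](F)(F)F.[K+] | starting material
4 | (5S)-4,4-dimethyl-5-vinylcyclohex-2-en-1-one | O=C1C=CC(C)(C)[C@H](C=C)C1 | intermediate
5 | (3S,5S)-4,4-dimethyl-3,5-divinylcyclohexan-1-one (trans, C2-symmetric) | O=C1C[C@@H](C=C)C(C)(C)[C@H](C=C)C1 | intermediate
6 | trimethylsilyl enol ether of 5 (either α-carbon, the two are equivalent) | C[Si](C)(C)OC1=C[C@@H](C=C)C(C)(C)[C@H](C=C)C1 | intermediate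
7 | 2-(hydroxymethyl) derivative of 5 at C12, CH2OH trans to the C11 vinyl | O=C1C[C@@H](C=C)C(C)(C)[C@H](C=C)[C@H]1CO | intermediate
8 | iodo ether ketone: trans-fused tetrahydrofuran C12–C18–O–C10–C11 on the cyclohexanone, CH2I on C10 trans to C15, vinyl on C1 | O=C1C[C@@H](C=C)C(C)(C)[C@H]2[C@H]1CO[C@@H]2CI | intermediate
9 | C13 alcohol of 8, OH on the ring A face of C2 and C18 | O[C@H]1C[C@@H](C=C)C(C)(C)[C@H]2[C@H]1CO[C@@H]2CI | intermediate
10 | C13 tert-butyldimethylsilyl ether of 9 | CC(C)(C)[Si](C)(C)O[C@H]1C[C@@H](C=C)C(C)(C)[C@H]2[C@H]1CO[C@@H]2CI | intermediate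
11 | but-2-yn-1-ol | CC#CCO | starting material
12 | (Z)-3-iodobut-2-en-1-ol | C/C(I)=C/CO | intermediate
13 | Z allylic alcohol: 10 with iodine replaced by C8(Me)=C7H–C6H2OH, C9 and C6 cis | CC(C)(C)[Si](C)(C)O[C@H]1C[C@@H](C=C)C(C)(C)[C@H]2[C@H]1CO[C@@H]2C/C(C)=C\CO | intermediate
14 | C6 methanesulfonate of 13 | CC(C)(C)[Si](C)(C)O[C@H]1C[C@@H](C=C)C(C)(C)[C@H]2[C@H]1CO[C@@H]2C/C(C)=C\COS(C)(=O)=O | intermediate
15 | C6 bromide corresponding to 13 | CC(C)(C)[Si](C)(C)O[C@H]1C[C@@H](C=C)C(C)(C)[C@H]2[C@H]1CO[C@@H]2C/C(C)=C\CBr | intermediate
16 | C6 phenyl sulfone corresponding to 13 | CC(C)(C)[Si](C)(C)O[C@H]1C[C@@H](C=C)C(C)(C)[C@H]2[C@H]1CO[C@@H]2C/C(C)=C\CS(=O)(=O)c3ccccc3 | intermediate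
17 | 16 with the C1 vinyl converted to CH2CH2OH (C3 alcohol) | CC(C)(C)[Si](C)(C)O[C@H]1C[C@@H](CCO)C(C)(C)[C@H]2[C@H]1CO[C@@H]2C/C(C)=C\CS(=O)(=O)c3ccccc3 | intermediate
18 | C3 aldehyde from 17 | CC(C)(C)[Si](C)(C)O[C@H]1C[C@@H](CC=O)C(C)(C)[C@H]2[C@H]1CO[C@@H]2C/C(C)=C\CS(=O)(=O)c3ccccc3 | intermediate
19 | ethyl 2-(triphenylphosphoranylidene)propanoate | CCOC(=O)C(C)=P(c1ccccc1)(c1ccccc1)c1ccccc1 | starting material
20 | ethyl (E)-enoate, C3H=C4(Me)–C5O2Et on C2 | CC(C)(C)[Si](C)(C)O[C@H]1C[C@@H](C/C=C(\C)C(=O)OCC)C(C)(C)[C@H]2[C@H]1CO[C@@H]2C/C(C)=C\CS(=O)(=O)c3ccccc3 | intermediate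
21 | (E)-allylic alcohol at C5 | CC(C)(C)[Si](C)(C)O[C@H]1C[C@@H](C/C=C(\C)CO)C(C)(C)[C@H]2[C@H]1CO[C@@H]2C/C(C)=C\CS(=O)(=O)c3ccccc3 | intermediate
22 | (E)-allylic bromide at C5 | CC(C)(C)[Si](C)(C)O[C@H]1C[C@@H](C/C=C(\C)CBr)C(C)(C)[C@H]2[C@H]1CO[C@@H]2C/C(C)=C\CS(=O)(=O)c3ccccc3 | intermediate
23 | macrocyclic sulfone: twelve-membered 3E,7Z-diene ring with PhSO2 on C6 (both epimers), tetrahydrofuran and C13 silyl ether as in 10 | CC(C)(C)[Si](C)(C)O[C@H]1C[C@H]2C/C=C(C)/CC(S(=O)(=O)c4ccccc4)/C=C(C)\C[C@H]3OC[C@@H]1[C@@H]3C2(C)C | intermediate
24 | macrocyclic 3E,7Z-diene with C18–O–C10 ether and C13 silyl ether | CC(C)(C)[Si](C)(C)O[C@H]1C[C@H]2C/C=C(C)/CC/C=C(C)\C[C@H]3OC[C@@H]1[C@@H]3C2(C)C | intermediate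
25 | (3R,4R),(7R,8S)-bis-epoxide of 24 | CC(C)(C)[Si](C)(C)O[C@H]1C[C@H]2C[C@H]4O[C@]4(C)CC[C@H]5O[C@@]5(C)C[C@H]3OC[C@@H]1[C@@H]3C2(C)C | intermediate
26 | bis-epoxy C13 alcohol | O[C@H]1C[C@H]2C[C@H]4O[C@]4(C)CC[C@H]5O[C@@]5(C)C[C@H]3OC[C@@H]1[C@@H]3C2(C)C | intermediate
27 | bis-epoxy C13 ketone with C18–O–C10 ether | O=C1C[C@H]2C[C@H]4O[C@]4(C)CC[C@H]5O[C@@]5(C)C[C@H]3OC[C@@H]1[C@@H]3C2(C)C | intermediate
28 | C10 alcohol of the target (12-methylene-13-ketone, both epoxides) | C=C1C(=O)C[C@H]2C[C@H]3O[C@]3(C)CC[C@H]3O[C@@]3(C)C[C@@H](O)[C@H]1C2(C)C | intermediate
29 | CNP0339728.4: 10-acetoxy-3,4:7,8-diepoxy-12(18)-methylene-13-ketone | C=C1C(=O)C[C@H]2C[C@H]3O[C@]3(C)CC[C@H]3O[C@@]3(C)C[C@@H](OC(C)=O)[C@H]1C2(C)C | target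

## Step count and least certain steps

Total: 20 steps. Longest linear sequence: 19 steps (steps 1–6 and 8–20); step 7 is a one-step side branch.

Step 2 (key step). The second insertion takes place at a β-carbon next to the quaternary carbon and may be slower than protodeboronation of the vinyl reagent, so the reaction may stall at the mono-adduct. Incomplete facial control would add the meso diastereomer. Fallback: the rhodium step is run with about one equivalent of 3 and stopped at 4, which is isolated. The second vinyl group is then added under substrate control by copper-catalysed conjugate addition of vinylmagnesium bromide with Me3SiCl (CuBr·SMe2, THF, −78 °C), anti to the vinyl group already present. This gives 6 directly and rejoins the route in the second stage of step 3. It makes no new compound (F0).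

Step 8. Reductive homocoupling of either iodide, hydrodehalogenation of the alkyl iodide, or partial loss of Z geometry at the alkenylnickel stage may erode the cross-coupling. Fallback, setting out from 10 and returning at 13: the iodide is displaced by LiC≡CH·H2NCH2CH2NH2 in DMSO to give the terminal alkyne F1. Deprotonation (n-BuLi) and ClCO2Me give the methyl ynoate F2. Syn carbocupration with Me2CuLi at −78 °C puts methyl on C8 and leaves C9 cis to the ester, giving the methyl (Z)-enoate F3. Reduction with i-Bu2AlH gives 13. The alkene geometry is then created by a stereospecific addition instead of being carried through a coupling.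

Step 15. Intermolecular alkylation to oligomers may outrun closure of the trans-bridged twelve-membered ring, and base may cause 1,4-elimination of HBr. Fallback, setting out from 10 and returning at 23: the ring is closed at C8–C9 instead, after C5–C6 has been made between two separate pieces.
- The C1 arm of 10 is built with the iodide kept: 9-BBN then NaOH/H2O2 gives the primary alcohol F4; Dess–Martin oxidation gives the aldehyde F5; Wittig reaction with 19 gives the ethyl (E)-enoate F6; i-Bu2AlH gives the (E)-allylic alcohol F7; CBr4/PPh3 gives the (E)-allylic bromide F8.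
- 12 is converted (MsCl, LiBr, then PhSO2Na) to (Z)-3-iodobut-2-enyl phenyl sulfone F9. Its anion (LiN(SiMe3)2, THF, −78 °C) alkylates F8 at the allylic bromide and gives the open-chain iodo sulfone F10.
- Intramolecular nickel-catalysed reductive coupling of the alkyl and alkenyl iodides of F10 (conditions of step 8, high dilution) gives 23.

Step 17. The conformational bias of the macrocycle may oppose the catalyst at one alkene, giving poor facial selectivity, and the second epoxidation may be slow.

Step 20. The ring–chain equilibrium may lie so far on the side of the cyclic ether that acylative trapping is too slow. The amine base may also add to the enone, or the ketone may be converted to an enol acetate. Fallback, setting out from 24 and returning at 29: the ether is opened before the epoxides exist, so that Lewis acid help can be used. Bu4NF gives the C13 alcohol F11. Dess–Martin oxidation gives the keto ether diene F12. Me3SiOTf/Et3N (CH2Cl2, −78 → 0 °C) silylates the ring oxygen while the C12 silyl enol ether expels it, and aqueous work-up gives the C10 trimethylsilyl ether enone F14. HF·pyridine followed by Ac2O/pyridine/DMAP gives F13, and the Shi epoxidation of step 17 applied to F13 gives 29.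

## Further compounds

F0 | step 2 | none | none
F1 | step 8 | terminal alkyne: 10 with iodine replaced by C≡CH | CC(C)(C)[Si](C)(C)O[C@H]1C[C@@H](C=C)C(C)(C)[C@H]2[C@H]1CO[C@@H]2CC#C
F2 | step 8 | methyl ynoate from F1 | CC(C)(C)[Si](C)(C)O[C@H]1C[C@@H](C=C)C(C)(C)[C@H]2[C@H]1CO[C@@H]2CC#CC(=O)OC
F3 | step 8 | methyl (Z)-enoate, C9 cis to the ester | CC(C)(C)[Si](C)(C)O[C@H]1C[C@@H](C=C)C(C)(C)[C@H]2[C@H]1CO[C@@H]2C/C(C)=C\C(=O)OC
F4 | step 15 | primary C3 alcohol with the C9 iodide kept | CC(C)(C)[Si](C)(C)O[C@H]1C[C@@H](CCO)C(C)(C)[C@H]2[C@H]1CO[C@@H]2CI
F5 | step 15 | C3 aldehyde with the C9 iodide kept | CC(C)(C)[Si](C)(C)O[C@H]1C[C@@H](CC=O)C(C)(C)[C@H]2[C@H]1CO[C@@H]2CI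
F6 | step 15 | ethyl (E)-enoate with the C9 iodide kept | CC(C)(C)[Si](C)(C)O[C@H]1C[C@@H](C/C=C(\C)C(=O)OCC)C(C)(C)[C@H]2[C@H]1CO[C@@H]2CI
F7 | step 15 | (E)-allylic alcohol with the C9 iodide kept | CC(C)(C)[Si](C)(C)O[C@H]1C[C@@H](C/C=C(\C)CO)C(C)(C)[C@H]2[C@H]1CO[C@@H]2CI
F8 | step 15 | (E)-allylic bromide with the C9 iodide kept | CC(C)(C)[Si](C)(C)O[C@H]1C[C@@H](C/C=C(\C)CBr)C(C)(C)[C@H]2[C@H]1CO[C@@H]2CI
F9 | step 15 | (Z)-3-iodobut-2-enyl phenyl sulfone | C/C(I)=C/CS(=O)(=O)c1ccccc1
F10 | step 15 | open-chain sulfone with C9 alkyl iodide and C8 alkenyl iodide (C6 epimers) | CC(C)(C)[Si](C)(C)O[C@H]1C[C@@H](C/C=C(\C)CC(S(=O)(=O)c3ccccc3)/C=C(C)\I)C(C)(C)[C@H]2[C@H]1CO[C@@H]2CI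
F11 | step 20 | C13 alcohol of the macrocyclic diene ether | O[C@H]1C[C@H]2C/C=C(C)/CC/C=C(C)\C[C@H]3OC[C@@H]1[C@@H]3C2(C)C
F12 | step 20 | keto ether 3E,7Z-diene | O=C1C[C@H]2C/C=C(C)/CC/C=C(C)\C[C@H]3OC[C@@H]1[C@@H]3C2(C)C
F13 | step 20 | 10-acetoxy-12(18)-methylene-13-keto 3E,7Z-diene | C=C1C(=O)C[C@H]2C/C=C(C)/CC/C=C(C)\C[C@@H](OC(C)=O)[C@H]1C2(C)C
F14 | step 20 | C10 trimethylsilyl ether of the methylene ketone diene | C=C1C(=O)C[C@H]2C/C=C(C)/CC/C=C(C)\C[C@@H](O[Si](C)(C)C)[C@H]1C2(C)C
A1 | alternative 1 | bicyclic 3E,7Z-diene, C13 tert-butyldimethylsilyl ether, C10 triethylsilyl ether, C12 methylene | C=C1[C@@H](O[Si](C)(C)C(C)(C)C)C[C@H]2C/C=C(C)/CC/C=C(C)\C[C@@H](O[Si](CC)(CC)CC)[C@H]1C2(C)C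
A2 | alternative 1 | open-chain precursor of A1 with C2 pinacol boronate and (E)-alkenyl iodide at C3 | C=C1[C@@H](O[Si](C)(C)C(C)(C)C)C[C@@H](CB2OC(C)(C)C(C)(C)O2)C(C)(C)[C@@H]1[C@H](O[Si](CC)(CC)CC)C/C(C)=C\CC/C(C)=C/I
A3 | alternative 2 | 4-methyl-5,6-dihydropyran-2-one on C11 of ring A | O=C1C=C(C)C[C@@H](O1)[C@@H]2[C@@H](COCc3ccc(OC)cc3)C(=O)C[C@@H](CO[Si](C)(C)C(C)(C)C)C2(C)C
A4 | alternative 2 | ring A aldehyde, C10 as formyl group on C11 | O=C[C@@H]1[C@@H](COCc2ccc(OC)cc2)C(=O)C[C@@H](CO[Si](C)(C)C(C)(C)C)C1(C)C
A5 | alternative 2 | trimethylsilyl dienolate of methyl 3-methylbut-2-enoate (silyl group assumed) | COC(=CC(C)=C)O[Si](C)(C)C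
A6 | alternative 3 | target skeleton with C12 silyloxymethyl in place of the methylene | O=C1C[C@H]2C[C@H]3O[C@]3(C)CC[C@H]3O[C@@]3(C)C[C@@H](OC(C)=O)[C@@H](C2(C)C)[C@H]1CO[Si](C)(C)C(C)(C)C
A7 | alternative 3 | fourteen-membered cembranoid with C1 isopropenyl and Z enone C11=C12–C13=O | O=C1C[C@H](C(C)=C)C[C@H]2O[C@]2(C)CC[C@H]2O[C@@]2(C)C[C@@H](OC(C)=O)/C=C1/CO[Si](C)(C)C(C)(C)C
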